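## Retrosynthetic overview

1. Target 21 ⇐ pentabenzyl ether 20 (global debenzylation) ⇐ carboxylate-directed C4–H olefination of dihydrobenzofuran acid 19 with acrylate 8.
2. 19 ⇐ methyl ester 18 ⇐ oxidative ring contraction of (2S)-flavanone 15: a 1,2-shift of ring A from C4 to C3 turns the pyranone ring into the trans-2,3-dihydrobenzofuran-3-carboxylate.
3. 15 ⇐ 2'-hydroxychalcone 14 by enantioselective oxa-Michael closure (sets C2) ⇐ C,O-dilithiated bromophenol (from 12) + Weinreb amide 10.
4. 8 ⇐ aryl Grignard from bromide 3 + methyl (R)-glycidate (source of the R centre) + acryloyl chloride; 10 ⇐ Heck reaction of 3.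
5. Ring order: the three benzene rings come from catechol; the pyranone ring is closed first (step 8) and then contracted to the dihydrofuran ring (step 9).

Assumption: the target is taken exactly as drawn, i.e. (2S,3S)-trans dihydrobenzofuran, (R)-configured lactate carbon, E enoate (9''-methyl lithospermate).

## Route

Step 1
Reactants: 1 catechol
Product: 2 1,2-bis(benzyloxy)benzene
Conditions: BnBr (2.2 equiv), K2CO3, DMF, 60 °C
Reagents that add atoms: benzyl bromide BrCc1ccccc1
Why: Williamson ether synthesis on both phenols; benzyl ethers survive every later step up to the final deprotection.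

Step 2
Reactants: 2 1,2-bis(benzyloxy)benzene
Product: 3 4-bromo-1,2-bis(benzyloxy)benzene
Conditions: NBS (1.05 equiv), MeCN, 0 °C to rt
Reagents that add atoms: N-bromosuccinimide O=C1CCC(=O)N1Br
Why: Electrophilic aromatic bromination goes para to an alkoxy group, as with veratrole, and gives the 4-bromide only.

Step 3
Reactants: 3 4-bromo-1,2-bis(benzyloxy)benzene; 4 methyl (2R)-oxirane-2-carboxylate; 5 acryloyl chloride
Product: 8 methyl (2R)-3-[3,4-bis(benzyloxy)phenyl]-2-(prop-2-enoyloxy)propanoate, via aryl Grignard 6 (not isolated), via magnesium alkoxide 7 (not isolated)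
Conditions: Mg, THF, 45 °C; CuI (10 mol %), 4 (1.1 equiv), −40 to −20 °C; then 5 (1.3 equiv), −20 to 0 °C
Reagents that add atoms: none
Why: Copper-catalysed Grignard opening of the glycidate at the unsubstituted C3 (SN2) leaves the C2 stereocentre untouched, so R is carried over, and the magnesium alkoxide is O-acylated in the same flask; the epoxide is kept in slight excess so that no Grignard reagent is left when the acid chloride is added.

Step 4
Reactants: 3 4-bromo-1,2-bis(benzyloxy)benzene; 9 N-methoxy-N-methylprop-2-enamide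
Product: 10 (2E)-3-[3,4-bis(benzyloxy)phenyl]-N-methoxy-N-methylprop-2-enamide
Conditions: Pd(OAc)2 (2 mol %), P(o-tol)3 (4 mol %), NaOAc, DMF, 110 °C
Reagents that add atoms: none
Why: Mizoroki–Heck reaction of an aryl bromide with an acrylamide; syn insertion and syn β-hydride elimination give the E-alkene.

Step 5
Reactants: 1 catechol
Product: 11 2-(benzyloxy)phenol
Conditions: BnBr (0.4 equiv based on catechol), K2CO3, acetone, reflux
Reagents that add atoms: benzyl bromide BrCc1ccccc1
Why: Williamson mono-alkylation with catechol in excess; unreacted catechol is washed out with water and the neutral bis-ether is removed by base extraction of the phenol.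

Step 6
Reactants: 11 2-(benzyloxy)phenol
Product: 12 2-(benzyloxy)-6-bromophenol
Conditions: NBS (1.0 equiv), i-Pr2NH (10 mol %), CH2Cl2, 0 °C
Reagents that add atoms: N-bromosuccinimide O=C1CCC(=O)N1Br
Why: Amine-mediated ortho-selective bromination of a phenol (the N-bromoamine is delivered through a hydrogen bond to the OH); C6 is the only free ortho position.

Step 7
Reactants: 12 2-(benzyloxy)-6-bromophenol; 10 (2E)-3-[3,4-bis(benzyloxy)phenyl]-N-methoxy-N-methylprop-2-enamide
Product: 14 (2E)-1-[3-(benzyloxy)-2-hydroxyphenyl]-3-[3,4-bis(benzyloxy)phenyl]prop-2-en-1-one, via dilithio phenoxide 13 (not isolated)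
Conditions: n-BuLi (2.1 equiv), THF, −78 °C; then 10, −78 to 0 °C; 1 M HCl
Reagents that add atoms: none
Why: O-deprotonation followed by bromine–lithium exchange gives the C,O-dilithio species, which adds once to the amide carbonyl (Weinreb ketone synthesis, no over-addition) and delivers the 2'-hydroxychalcone with the E-alkene intact.

Step 8
Reactants: 14 (2E)-1-[3-(benzyloxy)-2-hydroxyphenyl]-3-[3,4-bis(benzyloxy)phenyl]prop-2-en-1-one
Product: 15 (2S)-8-(benzyloxy)-2-[3,4-bis(benzyloxy)phenyl]-2,3-dihydro-4H-chromen-4-one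
Conditions: 1-[3,5-bis(trifluoromethyl)phenyl]-3-(3,3-dimethyl-1-{[tris(4-methoxyphenyl)-λ5-phosphanylidene]amino}butan-2-yl)thiourea (10 mol %, antipode chosen to give the 2S flavanone), toluene, −20 °C, 48 h; AcOH quench at about 90 % conversion; one recrystallisation
Reagents that add atoms: none
Why: Proposed new method: an enantioselective 6-endo-trig oxa-Michael closure of an unactivated 2'-hydroxychalcone under bifunctional iminophosphorane–thiourea catalysis, in which the superbasic P=N site fully deprotonates the chelated 2'-OH and so breaks the OH···O=C hydrogen bond that holds the phenol away from the β-carbon, the thiourea N–H pair binds the enone/enolate oxygen, the tight chiral aminophosphonium–phenoxide ion pair closes on one enone face to set C2, and C-protonation of the enolate by the aminophosphonium releases the catalyst; the reaction is stopped before equilibrium so that retro-Michael erosion stays small, the tert-leucine-derived catalyst is accessible as either mirror image and the one that leads to 15 is assigned by the first run (chiral HPLC, CD); the closest known reactions are the cinchona-thiourea oxa-Michael synthesis of flavanones from activated alkylidene β-ketoesters and iminophosphorane-catalysed oxa-Michael additions of alcohols to unactivated enoates.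

Step 9
Reactants: 15 (2S)-8-(benzyloxy)-2-[3,4-bis(benzyloxy)phenyl]-2,3-dihydro-4H-chromen-4-one
Product: 18 methyl (2S,3S)-7-(benzyloxy)-2-[3,4-bis(benzyloxy)phenyl]-2,3-dihydro-1-benzofuran-3-carboxylate, via enol ether 16 (not isolated), via iodanyl ketal 17 (not isolated)
Conditions: PhI(OAc)2 (1.2 equiv), H2SO4 (20 mol %), HC(OMe)3, 0 °C to rt; aq. NaHCO3
Reagents that add atoms: trimethyl orthoformate COC(OC)OC; water O
Why: Oxidative ring contraction of a flavanone with trivalent iodine (a 1,2-aryl shift, not pericyclic): the enol ether is attacked at C3 anti to the 2-aryl group, the C4–C4a bond antiperiplanar to the equatorial C3–I bond migrates to C3 with inversion as iodobenzene leaves, and the dimethoxycarbenium ion is quenched to the methyl ester, which places CO2Me trans to the aryl group (3S) while C2 is untouched.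

Step 10
Reactants: 18 methyl (2S,3S)-7-(benzyloxy)-2-[3,4-bis(benzyloxy)phenyl]-2,3-dihydro-1-benzofuran-3-carboxylate
Product: 19 (2S,3S)-7-(benzyloxy)-2-[3,4-bis(benzyloxy)phenyl]-2,3-dihydro-1-benzofuran-3-carboxylic acid
Conditions: LiOH·H2O (3 equiv), THF/H2O 3:1, 0 °C to rt; 1 M HCl
Reagents that add atoms: lithium hydroxide [Li+].[OH-]
Why: Saponification of the methyl ester; the trans acid is the thermodynamic isomer, so C3 is not at risk, and the cold conditions avoid E1cB ring opening at C2.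

Step 11
Reactants: 19 (2S,3S)-7-(benzyloxy)-2-[3,4-bis(benzyloxy)phenyl]-2,3-dihydro-1-benzofuran-3-carboxylic acid; 8 methyl (2R)-3-[3,4-bis(benzyloxy)phenyl]-2-(prop-2-enoyloxy)propanoate
Product: 20 (2S,3S)-7-(benzyloxy)-2-[3,4-bis(benzyloxy)phenyl]-4-[(1E)-3-{[(2R)-3-[3,4-bis(benzyloxy)phenyl]-1-methoxy-1-oxopropan-2-yl]oxy}-3-oxoprop-1-en-1-yl]-2,3-dihydro-1-benzofuran-3-carboxylic acid
Conditions: Pd(OAc)2 (5 mol %), N-acetyl-L-isoleucine (10 mol %), KHCO3 (2 equiv), O2 (1 atm), t-AmylOH, 85 °C; 1 M HCl work-up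
Reagents that add atoms: none
Why: Carboxylate-directed ortho C–H olefination (Fujiwara–Moritani type, divalent palladium with an N-acyl amino acid ligand, O2 as oxidant) through a six-membered palladacycle at C4, the only free ortho position of the arylacetic acid unit; β-hydride elimination gives the E-enoate and no stereocentre is touched.

Step 12
Reactants: 20 (2S,3S)-7-(benzyloxy)-2-[3,4-bis(benzyloxy)phenyl]-4-[(1E)-3-{[(2R)-3-[3,4-bis(benzyloxy)phenyl]-1-methoxy-1-oxopropan-2-yl]oxy}-3-oxoprop-1-en-1-yl]-2,3-dihydro-1-benzofuran-3-carboxylic acid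
Product: 21 (2S,3S)-2-(3,4-dihydroxyphenyl)-4-[(1E)-3-{[(2R)-3-(3,4-dihydroxyphenyl)-1-methoxy-1-oxopropan-2-yl]oxy}-3-oxoprop-1-en-1-yl]-7-hydroxy-2,3-dihydro-1-benzofuran-3-carboxylic acid
Conditions: BCl3 (12 equiv), C6HMe5 (15 equiv), CH2Cl2, −78 °C; MeOH quench
Reagents that add atoms: none
Why: Lewis acid debenzylation with a non-Lewis-basic cation scavenger removes all five aryl benzyl ethers at −78 °C as benzylpentamethylbenzene and leaves the methyl ester, the enoate, the alkene and the three stereocentres alone (hydrogenolysis is excluded by the alkene).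

## Compound list

1 | catechol (benzene-1,2-diol) | Oc1ccccc1O | starting material
2 | 1,2-bis(benzyloxy)benzene | c1ccc(COc2ccccc2OCc2ccccc2)cc1 | intermediate
3 | 4-bromo-1,2-bis(benzyloxy)benzene | Brc1ccc(OCc2ccccc2)c(OCc2ccccc2)c1 | intermediate
4 | methyl (2R)-oxirane-2-carboxylate | COC(=O)[C@H]1CO1 | starting material
5 | acryloyl chloride | C=CC(=O)Cl | starting material
6 | [3,4-bis(benzyloxy)phenyl]magnesium bromide | Br[Mg]c1ccc(OCc2ccccc2)c(OCc2ccccc2)c1 | intermediate (not isolated)
7 | bromomagnesium alkoxide of methyl (2R)-3-[3,4-bis(benzyloxy)phenyl]-2-hydroxypropanoate | COC(=O)[C@H](O[Mg]Br)Cc1ccc(OCc2ccccc2)c(OCc2ccccc2)c1 | intermediate (not isolated)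
8 | methyl (2R)-3-[3,4-bis(benzyloxy)phenyl]-2-(prop-2-enoyloxy)propanoate | COC(=O)[C@@H](Cc1ccc(OCc2ccccc2)c(OCc2ccccc2)c1)OC(=O)C=C | intermediate
9 | N-methoxy-N-methylprop-2-enamide | C=CC(=O)N(C)OC | starting material
10 | (2E)-3-[3,4-bis(benzyloxy)phenyl]-N-methoxy-N-methylprop-2-enamide | CON(C)C(=O)/C=C/c1ccc(OCc2ccccc2)c(OCc2ccccc2)c1 | intermediate
11 | 2-(benzyloxy)phenol | Oc1ccccc1OCc1ccccc1 | intermediate
12 | 2-(benzyloxy)-6-bromophenol | Oc1c(Br)cccc1OCc1ccccc1 | intermediate
13 | lithium 2-(benzyloxy)-6-lithiophenoxide | [Li]Oc1c([Li])cccc1OCc1ccccc1 | intermediate (not isolated)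
14 | (2E)-1-[3-(benzyloxy)-2-hydroxyphenyl]-3-[3,4-bis(benzyloxy)phenyl]prop-2-en-1-one | O=C(/C=C/c1ccc(OCc2ccccc2)c(OCc2ccccc2)c1)c1cccc(OCc2ccccc2)c1O | intermediate
15 | (2S)-8-(benzyloxy)-2-[3,4-bis(benzyloxy)phenyl]-2,3-dihydro-4H-chromen-4-one | O=C1C[C@@H](c2ccc(OCc3ccccc3)c(OCc3ccccc3)c2)Oc2c(OCc3ccccc3)cccc21 | intermediate
16 | (2S)-8-(benzyloxy)-2-[3,4-bis(benzyloxy)phenyl]-4-methoxy-2H-chromene | COC1=C[C@@H](c2ccc(OCc3ccccc3)c(OCc3ccccc3)c2)Oc2c(OCc3ccccc3)cccc21 | intermediate (not isolated)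
17 | trans-(2R,3R)-{8-(benzyloxy)-2-[3,4-bis(benzyloxy)phenyl]-4,4-dimethoxy-3,4-dihydro-2H-chromen-3-yl}(phenyl)-λ3-iodanyl acetate | COC1(OC)[C@H](I(OC(C)=O)c2ccccc2)[C@@H](c2ccc(OCc3ccccc3)c(OCc3ccccc3)c2)Oc2c(OCc3ccccc3)cccc21 | intermediate (not isolated)
18 | methyl (2S,3S)-7-(benzyloxy)-2-[3,4-bis(benzyloxy)phenyl]-2,3-dihydro-1-benzofuran-3-carboxylate (trans) | COC(=O)[C@@H]1[C@@H](c2ccc(OCc3ccccc3)c(OCc3ccccc3)c2)Oc2c(OCc3ccccc3)cccc21 | intermediate
19 | (2S,3S)-7-(benzyloxy)-2-[3,4-bis(benzyloxy)phenyl]-2,3-dihydro-1-benzofuran-3-carboxylic acid (trans) | OC(=O)[C@@H]1[C@@H](c2ccc(OCc3ccccc3)c(OCc3ccccc3)c2)Oc2c(OCc3ccccc3)cccc21 | intermediate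
20 | (2S,3S)-7-(benzyloxy)-2-[3,4-bis(benzyloxy)phenyl]-4-[(1E)-3-{[(2R)-3-[3,4-bis(benzyloxy)phenyl]-1-methoxy-1-oxopropan-2-yl]oxy}-3-oxoprop-1-en-1-yl]-2,3-dihydro-1-benzofuran-3-carboxylic acid | COC(=O)[C@@H](Cc1ccc(OCc2ccccc2)c(OCc2ccccc2)c1)OC(=O)/C=C/c1ccc(OCc2ccccc2)c2c1[C@H](C(=O)O)[C@@H](c1ccc(OCc3ccccc3)c(OCc3ccccc3)c1)O2 | intermediate
21 | (2S,3S)-2-(3,4-dihydroxyphenyl)-4-[(1E)-3-{[(2R)-3-(3,4-dihydroxyphenyl)-1-methoxy-1-oxopropan-2-yl]oxy}-3-oxoprop-1-en-1-yl]-7-hydroxy-2,3-dihydro-1-benzofuran-3-carboxylic acid | COC(=O)[C@@H](Cc1ccc(O)c(O)c1)OC(=O)/C=C/c1ccc(O)c2c1[C@H](C(=O)O)[C@@H](c1ccc(O)c(O)c1)O2 | target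

## Step count and risks

Total steps: 12. Longest linear sequence: 9 steps (1, 2, 4, 7, 8, 9, 10, 11, 12).

**Step 8 (proposed new step).** The risks are a slow reaction with the electron-rich enone, modest facial selectivity, and loss of ee through the retro-Michael reaction near equilibrium. The fallback uses known chemistry and sets out from 14. Heating 14 with NaOAc in EtOH at reflux closes it to the racemic 8-(benzyloxy)-2-[3,4-bis(benzyloxy)phenyl]-2,3-dihydro-4H-chromen-4-one F1. F1 is then resolved kinetically by asymmetric transfer hydrogenation with RuCl(p-cymene)[(R,R)-TsNCH(Ph)CH(Ph)NH2] (1 mol %) and HCO2H/Et3N at rt, the catalyst antipode being confirmed on a test scale. The 2R ketone is reduced to the cis alcohol (2R,4R)-8-(benzyloxy)-2-[3,4-bis(benzyloxy)phenyl]-3,4-dihydro-2H-chromen-4-ol F2, and the unreduced 2S ketone is recovered at slightly over 50 % conversion in high ee. The fallback comes back to the route at 15, at the cost of half the material.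

**Step 9.** The risks are a competing 2→3 shift of the electron-rich ring B leading to the isoflavone, attack of the oxidant on the dialkoxyarene, and acid-induced erosion at C2.

**Step 12.** The risk is that BCl3 ionises the benzylic C2–O bond of the dihydrobenzofuran, which could open the ring, epimerise C2 or alkylate the scavenger, or that debenzylation is incomplete. The fallback sets out from 19 and 8 and swaps the protecting groups before the coupling.
- Hydrogenolysis of 19 (H2, Pd/C, EtOAc/MeOH; no alkene is present yet) gives (2S,3S)-2-(3,4-dihydroxyphenyl)-7-hydroxy-2,3-dihydro-1-benzofuran-3-carboxylic acid F3.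
- TBSCl/imidazole in DMF, followed by a mild aqueous work-up that cleaves the silyl ester, converts F3 into (2S,3S)-7-[(tert-butyldimethylsilyl)oxy]-2-{3,4-bis[(tert-butyldimethylsilyl)oxy]phenyl}-2,3-dihydro-1-benzofuran-3-carboxylic acid F4.
- 8, which has no sensitive cyclic ether, is debenzylated with BCl3/C6HMe5 at −78 °C to methyl (2R)-3-(3,4-dihydroxyphenyl)-2-(prop-2-enoyloxy)propanoate F5.
- F5 is silylated in the same way to methyl (2R)-3-{3,4-bis[(tert-butyldimethylsilyl)oxy]phenyl}-2-(prop-2-enoyloxy)propanoate F6.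
- F4 and F6 are joined under the conditions of step 11 to the penta-O-(tert-butyldimethylsilyl) ether of 21 F7.
- HF·pyridine in THF at 0 °C removes the silyl groups without any Lewis acid, and the fallback comes back to the route at 21.

## Further compounds

F1 | step 8 | rac-8-(benzyloxy)-2-[3,4-bis(benzyloxy)phenyl]-2,3-dihydro-4H-chromen-4-one | O=C1CC(c2ccc(OCc3ccccc3)c(OCc3ccccc3)c2)Oc2c(OCc3ccccc3)cccc21
F2 | step 8 | (2R,4R)-8-(benzyloxy)-2-[3,4-bis(benzyloxy)phenyl]-3,4-dihydro-2H-chromen-4-ol | O[C@@H]1C[C@H](c2ccc(OCc3ccccc3)c(OCc3ccccc3)c2)Oc2c(OCc3ccccc3)cccc21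
F3 | step 12 | (2S,3S)-2-(3,4-dihydroxyphenyl)-7-hydroxy-2,3-dihydro-1-benzofuran-3-carboxylic acid | OC(=O)[C@@H]1[C@@H](c2ccc(O)c(O)c2)Oc2c(O)cccc21
F4 | step 12 | (2S,3S)-7-[(tert-butyldimethylsilyl)oxy]-2-{3,4-bis[(tert-butyldimethylsilyl)oxy]phenyl}-2,3-dihydro-1-benzofuran-3-carboxylic acid | OC(=O)[C@@H]1[C@@H](c2ccc(O[Si](C)(C)C(C)(C)C)c(O[Si](C)(C)C(C)(C)C)c2)Oc2c(O[Si](C)(C)C(C)(C)C)cccc21
F5 | step 12 | methyl (2R)-3-(3,4-dihydroxyphenyl)-2-(prop-2-enoyloxy)propanoate | COC(=O)[C@@H](Cc1ccc(O)c(O)c1)OC(=O)C=C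
F6 | step 12 | methyl (2R)-3-{3,4-bis[(tert-butyldimethylsilyl)oxy]phenyl}-2-(prop-2-enoyloxy)propanoate | COC(=O)[C@@H](Cc1ccc(O[Si](C)(C)C(C)(C)C)c(O[Si](C)(C)C(C)(C)C)c1)OC(=O)C=C
F7 | step 12 | penta-O-(tert-butyldimethylsilyl) ether of 21 | COC(=O)[C@@H](Cc1ccc(O[Si](C)(C)C(C)(C)C)c(O[Si](C)(C)C(C)(C)C)c1)OC(=O)/C=C/c1ccc(O[Si](C)(C)C(C)(C)C)c2c1[C@H](C(=O)O)[C@@H](c1ccc(O[Si](C)(C)C(C)(C)C)c(O[Si](C)(C)C(C)(C)C)c1)O2
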